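The route rests on opening ring B by a retro-[4+2] across C5–C10 (ring fusion) and C6–C7, which also opens ring A and leaves an acyclic 1,7,9-decatriene (drimane numbering). The key intramolecular Diels–Alder reaction exploits ring B, whose methylene-bearing C8 and C9 become the inner diene carbons: diene C7=C8–C9=C10 adds to a C5=C6 enal through the tether C1–C4, closing both rings and setting the trans fusion (C5, C10) under control of the C3 ester. C8 carries CH2SiMe3 and C9 the umbelliferyl ether, so the C8=C9 cycloadduct is an allylsilane; protodesilylation then gives the exocyclic methylene and C9–H. The C6 formyl activator is removed by decarbonylation.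

Key step: step 9

Remark on numbering and configuration: drimane numbering is used throughout (ring A = C1–C5 and C10; ring B = C5–C10; C11 = OCH2 on C9; C12 = methylene carbon on C8). The target as drawn is (3R,5S,9R,10R): trans-fused, with the C3 ester and the C9 arm both equatorial.

Step 1
Reactants: 1 3-bromopropanoyl chloride; 2 trimethyl(3-methylbut-2-en-1-yl)silane
Product: 3 1-bromo-4,4-dimethylhex-5-en-3-one
Conditions: AlCl3 (1.1 equiv), CH2Cl2, −78 °C
Reagents that add atoms: none
Why: Hosomi–Sakurai acylation of an allylsilane: the acylium ion attacks the dimethyl-bearing γ-carbon (SE2′), so the C3–C4 bond forms at the future quaternary C4 and the vinyl group (C5=C6) is released; no stereocentre is formed.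

Step 2
Reactants: 3 1-bromo-4,4-dimethylhex-5-en-3-one
Product: 4 (3R)-1-bromo-4,4-dimethylhex-5-en-3-ol
Conditions: (S)-2-methyl-CBS-oxazaborolidine (20 mol%), catecholborane (1.5 equiv), toluene, −78 → −40 °C; pH 7 buffer
Reagents that add atoms: none
Why: Corey–Bakshi–Shibata reduction: the tert-alkyl group is the large substituent, so the (S)-catalyst should deliver hydride to give the (R)-carbinol (C3 of the target), and catecholborane spares the vinyl group.

Step 3
Reactants: 4 (3R)-1-bromo-4,4-dimethylhex-5-en-3-ol; 5 3-methylbutanoyl chloride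
Product: 6 (3R)-1-bromo-4,4-dimethylhex-5-en-3-yl 3-methylbutanoate
Conditions: pyridine, DMAP (cat.), CH2Cl2, 0 → 25 °C
Reagents that add atoms: none
Why: DMAP-catalysed esterification of the hindered secondary alcohol installs the final isovalerate, which also protects C3–O for the rest of the route; the stereocentre is not touched.

Step 4
Reactants: 6 (3R)-1-bromo-4,4-dimethylhex-5-en-3-yl 3-methylbutanoate; 7 3,3-diethoxyprop-1-ene
Product: 8 (3R,5E)-1-bromo-7,7-diethoxy-4,4-dimethylhept-5-en-3-yl 3-methylbutanoate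
Conditions: second-generation Hoveyda–Grubbs catalyst (5 mol%), 7 (5 equiv), CH2Cl2, 40 °C
Reagents that add atoms: none
Why: Olefin cross-metathesis of the vinyl group on the quaternary carbon (it does not homodimerise) with excess acrolein acetal should give the E-configured masked enal; E geometry is the thermodynamic outcome.

Step 5
Reactants: 9 but-2-yn-1-ol; 10 (2-bromoprop-2-en-1-yl)trimethylsilane
Product: 13 (2Z)-3-iodo-2-[3-(trimethylsilyl)prop-1-en-2-yl]but-2-en-1-ol, via vinyl Grignard reagent 11 (not isolated), via cyclic magnesium alkoxide 12 (not isolated)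
Conditions: 10 (2.5 equiv), Mg, THF, 40 °C; add 9, THF/toluene, 80 °C; then I2, THF, −78 → 0 °C
Reagents that add atoms: iodine, II
Why: Alkoxide-directed anti-carbomagnesiation of a propargylic alcohol: the alkenyl group adds to the alkyne carbon next to CH2OH and magnesium is held on the distal carbon in a five-membered chelate, so iodinolysis with retention gives the Z-iodide and fixes the C9=C10 geometry (methyl cis to the C8 unit).

Step 6
Reactants: 13 (2Z)-3-iodo-2-[3-(trimethylsilyl)prop-1-en-2-yl]but-2-en-1-ol; 14 7-hydroxy-2H-chromen-2-one (umbelliferone)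
Product: 15 7-({(2Z)-3-iodo-2-[3-(trimethylsilyl)prop-1-en-2-yl]but-2-en-1-yl}oxy)-2H-chromen-2-one
Conditions: PPh3, DIAD, THF, 0 → 25 °C
Reagents that add atoms: none
Why: Mitsunobu etherification of a primary allylic alcohol with an acidic phenol; SN2 at CH2 is expected because the SN2′ terminus is fully substituted, and the alkene geometry is not affected.

Step 7
Reactants: 8 (3R,5E)-1-bromo-7,7-diethoxy-4,4-dimethylhept-5-en-3-yl 3-methylbutanoate; 15 7-({(2Z)-3-iodo-2-[3-(trimethylsilyl)prop-1-en-2-yl]but-2-en-1-yl}oxy)-2H-chromen-2-one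
Product: 17 (2E,5R,8Z)-1,1-diethoxy-4,4,8-trimethyl-9-{[(2-oxo-2H-chromen-7-yl)oxy]methyl}-10-[(trimethylsilyl)methyl]undeca-2,8,10-trien-5-yl 3-methylbutanoate, via alkylzinc bromide 16 (not isolated)
Conditions: 8, Zn dust, LiCl, THF, 50 °C; then 15, Pd2(dba)3 (2.5 mol%), SPhos (10 mol%), THF, 25–40 °C
Reagents that add atoms: none
Why: LiCl-mediated zinc insertion into the primary bromide followed by Negishi sp3–sp2 coupling forms C1–C10 with retention of the alkene geometry (tether cis to CH2OAr); ester, acetal and lactone tolerate the alkylzinc halide.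

Step 8
Reactants: 17 (2E,5R,8Z)-1,1-diethoxy-4,4,8-trimethyl-9-{[(2-oxo-2H-chromen-7-yl)oxy]methyl}-10-[(trimethylsilyl)methyl]undeca-2,8,10-trien-5-yl 3-methylbutanoate
Product: 18 (2E,5R,8Z)-4,4,8-trimethyl-1-oxo-9-{[(2-oxo-2H-chromen-7-yl)oxy]methyl}-10-[(trimethylsilyl)methyl]undeca-2,8,10-trien-5-yl 3-methylbutanoate
Conditions: PPTS (10 mol%), acetone/H2O 10:1, 25 °C; used at once
Reagents that add atoms: water, O
Why: Acetal hydrolysis: the α,β-unsaturated acetal ionises to an allylic oxocarbenium ion under acid mild enough for the dienylmethylsilane, and any Z-enal equilibrates to E.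

Step 9
Reactants: 18 (2E,5R,8Z)-4,4,8-trimethyl-1-oxo-9-{[(2-oxo-2H-chromen-7-yl)oxy]methyl}-10-[(trimethylsilyl)methyl]undeca-2,8,10-trien-5-yl 3-methylbutanoate
Product: 19 (3R,5S,6R,10R)-6-formyl-11-[(2-oxo-2H-chromen-7-yl)oxy]-12-(trimethylsilyl)drim-8-en-3-yl 3-methylbutanoate
Conditions: Me2AlCl (1.5 equiv), CH2Cl2, −78 → −30 °C; aq. NaHCO3
Reagents that add atoms: none
Why: Lewis-acid-promoted intramolecular Diels–Alder reaction of a 1,7,9-decatrienal: Me2AlCl lowers the LUMO of the (E)-enal C5=C6, which adds suprafacially to the s-cis diene C7=C8–C9=C10 in a concerted, asynchronous [4+2] step with the C5–C10 bond more advanced. The closest known reaction type is the Lewis-acid-promoted cyclisation of terminally activated (E)-deca-2,7,9-trienals to trans-fused octalins. Ring B is closed as the cyclohexene of the [4+2] itself (bonds C5–C10 and C6–C7), and ring A is closed by the C5–C10 bond through the four-carbon tether C1–C4 in a chair-like, fused arrangement. C5 and C10 arise trans because the aluminium-bound formyl group sits endo, which for an (E)-dienophile enforces the anti ring fusion, and the angular methyl is the inside substituent of C10 fixed in step 5; their absolute sense follows from C3, whose isovalerate takes the equatorial site of the chair tether, while C6 (formyl cis to H5) follows from the E geometry and is erased in step 10. The step needs fused regiochemistry (secured by the short tether), endo selectivity (E-enal plus Lewis acid) and π-facial selectivity (equatorial C3 ester beside the C4 gem-dimethyl group, which also speeds closure); the low temperature should suppress [1,5]-hydrogen shift in the diene and ionisation of the allylic aryl ether.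

Step 10
Reactants: 19 (3R,5S,6R,10R)-6-formyl-11-[(2-oxo-2H-chromen-7-yl)oxy]-12-(trimethylsilyl)drim-8-en-3-yl 3-methylbutanoate
Product: 20 (3R,5S,10R)-11-[(2-oxo-2H-chromen-7-yl)oxy]-12-(trimethylsilyl)drim-8-en-3-yl 3-methylbutanoate
Conditions: RhCl(PPh3)3 (1.1 equiv), toluene, 110 °C
Reagents that add atoms: none
Why: Tsuji–Wilkinson decarbonylation (formyl C–H insertion, CO extrusion, C–H reductive elimination) turns C6 into CH2; the tetrasubstituted allylsilane, the ester and the coumarin should be inert to the rhodium reagent.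

Step 11
Reactants: 20 (3R,5S,10R)-11-[(2-oxo-2H-chromen-7-yl)oxy]-12-(trimethylsilyl)drim-8-en-3-yl 3-methylbutanoate
Product: 21 (3R,5S,9R,10R)-11-[(2-oxo-2H-chromen-7-yl)oxy]drim-8(12)-en-3-yl 3-methylbutanoate (CNP0295317.1)
Conditions: CF3CO2H (3 equiv), CH2Cl2, −20 → 0 °C; NaHCO3
Reagents that add atoms: none
Why: SE2′ protodesilylation of the allylsilane: the proton should add to C9 axially on the face opposite the axial C10 methyl (setting 9R with CH2OAr equatorial), and the β-silyl cation at C8 loses silicon to give the exocyclic C8=C12 double bond.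

Compound list
1 | 3-bromopropanoyl chloride | O=C(Cl)CCBr | starting material
2 | trimethyl(3-methylbut-2-en-1-yl)silane | CC(C)=CC[Si](C)(C)C | starting material
3 | 1-bromo-4,4-dimethylhex-5-en-3-one | C=CC(C)(C)C(=O)CCBr | intermediate
4 | (3R)-1-bromo-4,4-dimethylhex-5-en-3-ol | C=CC(C)(C)[C@H](O)CCBr | intermediate
5 | 3-methylbutanoyl chloride | CC(C)CC(=O)Cl | starting material
6 | (3R)-1-bromo-4,4-dimethylhex-5-en-3-yl 3-methylbutanoate | C=CC(C)(C)[C@H](OC(=O)CC(C)C)CCBr | intermediate
7 | 3,3-diethoxyprop-1-ene (acrolein diethyl acetal) | C=CC(OCC)OCC | starting material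
8 | (3R,5E)-1-bromo-7,7-diethoxy-4,4-dimethylhept-5-en-3-yl 3-methylbutanoate | CCOC(OCC)/C=C/C(C)(C)[C@H](OC(=O)CC(C)C)CCBr | intermediate
9 | but-2-yn-1-ol | CC#CCO | starting material
10 | (2-bromoprop-2-en-1-yl)trimethylsilane | C=C(Br)C[Si](C)(C)C | starting material
11 | bromo[3-(trimethylsilyl)prop-1-en-2-yl]magnesium (vinyl Grignard reagent) | C=C([Mg]Br)C[Si](C)(C)C | intermediate
12 | 3-methyl-4-[3-(trimethylsilyl)prop-1-en-2-yl]-2,5-dihydro-1,2-oxamagnesole (cyclic magnesium alkoxide) | CC1=C(CO[Mg]1)C(=C)C[Si](C)(C)C | intermediate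
13 | (2Z)-3-iodo-2-[3-(trimethylsilyl)prop-1-en-2-yl]but-2-en-1-ol | C/C(I)=C(/CO)C(=C)C[Si](C)(C)C | intermediate
14 | 7-hydroxy-2H-chromen-2-one (umbelliferone) | O=c1ccc2ccc(O)cc2o1 | starting material
15 | 7-({(2Z)-3-iodo-2-[3-(trimethylsilyl)prop-1-en-2-yl]but-2-en-1-yl}oxy)-2H-chromen-2-one | C/C(I)=C(/COc1ccc2ccc(=O)oc2c1)C(=C)C[Si](C)(C)C | intermediate
16 | bromo[(3R,5E)-7,7-diethoxy-4,4-dimethyl-3-(3-methylbutanoyloxy)hept-5-en-1-yl]zinc (alkylzinc bromide) | CCOC(OCC)/C=C/C(C)(C)[C@H](OC(=O)CC(C)C)CC[Zn]Br | intermediate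
17 | (2E,5R,8Z)-1,1-diethoxy-4,4,8-trimethyl-9-{[(2-oxo-2H-chromen-7-yl)oxy]methyl}-10-[(trimethylsilyl)methyl]undeca-2,8,10-trien-5-yl 3-methylbutanoate | CCOC(OCC)/C=C/C(C)(C)[C@H](OC(=O)CC(C)C)CC/C(C)=C(\COc1ccc2ccc(=O)oc2c1)C(=C)C[Si](C)(C)C | intermediate
18 | (2E,5R,8Z)-4,4,8-trimethyl-1-oxo-9-{[(2-oxo-2H-chromen-7-yl)oxy]methyl}-10-[(trimethylsilyl)methyl]undeca-2,8,10-trien-5-yl 3-methylbutanoate | O=C/C=C/C(C)(C)[C@H](OC(=O)CC(C)C)CC/C(C)=C(\COc1ccc2ccc(=O)oc2c1)C(=C)C[Si](C)(C)C | intermediate
19 | (3R,5S,6R,10R)-6-formyl-11-[(2-oxo-2H-chromen-7-yl)oxy]-12-(trimethylsilyl)drim-8-en-3-yl 3-methylbutanoate | C[Si](C)(C)CC=1C[C@@H](C=O)[C@@H]2C(C)(C)[C@H](OC(=O)CC(C)C)CC[C@@]2(C)C=1COc1ccc2ccc(=O)oc2c1 | intermediate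
20 | (3R,5S,10R)-11-[(2-oxo-2H-chromen-7-yl)oxy]-12-(trimethylsilyl)drim-8-en-3-yl 3-methylbutanoate | C[Si](C)(C)CC=1CC[C@@H]2C(C)(C)[C@H](OC(=O)CC(C)C)CC[C@@]2(C)C=1COc1ccc2ccc(=O)oc2c1 | intermediate
21 | (3R,5S,9R,10R)-11-[(2-oxo-2H-chromen-7-yl)oxy]drim-8(12)-en-3-yl 3-methylbutanoate (CNP0295317.1) | C=C1CC[C@@H]2C(C)(C)[C@H](OC(=O)CC(C)C)CC[C@@]2(C)[C@@H]1COc1ccc2ccc(=O)oc2c1 | target

Total step count: 11. Longest linear sequence: 9 steps (steps 1–4 and 7–11); the shorter branch is steps 5–6.

Steps most likely to fail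

Step 9 (key cycloaddition). Three processes may intervene. The C3 ester may discriminate the two diene faces poorly, because the neighbouring gem-dimethyl group erodes its equatorial preference. Exo (cis-fused) closure may compete, because the inside methyl on C10 meets the axial C4 methyl in the endo chair. The Lewis acid may ionise the allylic aryl ether. The fallback replaces the metal Lewis acid by catalyst-controlled iminium activation and sets out from 18. Compound 18 is treated with (2R,5R)-5-benzyl-2-tert-butyl-3-methylimidazolidin-4-one trifluoroacetate (20 mol%, MeCN/H2O, −20 °C); the antipode that reinforces the C3 bias is to be used and is drawn here as 2R,5R. Condensation gives the iminium ion F1, which should undergo the same endo [4+2] closure to the cycloadduct iminium ion F2. Hydrolysis in the wet medium frees the catalyst and the route is rejoined at 19.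

Step 11 (protodesilylation). The proton may be delivered to the wrong face of C9, the acid may move the new exocyclic double bond into ring B, or the aryloxide may be lost by vinylogous elimination with the silyl group. The fallback corrects C9 under thermodynamic control and sets out from the crude product of step 11 (21 with its C9 epimer). Lemieux–Johnson cleavage of the exocyclic methylene (OsO4 cat., NaIO4, 2,6-lutidine, dioxane/H2O) gives the 12-nor-8-ketones, the unwanted (9S)-ketone F3 and the (9R)-ketone F4. Brief equilibration (DBU cat., CH2Cl2, 0 °C) should move C9 into the equatorial arrangement of F4. Non-basic methylenation (Zn, CH2Br2, TiCl4, THF), which leaves the ester and the lactone alone, restores C12 and the route is rejoined at 21. Ring-olefin isomers do not give these ketones and are removed at this stage.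

Step 4 (cross-metathesis). Metathesis at the vinyl group on the quaternary carbon may be slow or incomplete while the acetal partner is consumed by self-metathesis. The fallback builds the enal by carbonyl olefination and sets out from 6. Ozonolysis (O3, CH2Cl2, −78 °C; Me2S) gives the aldehyde F5. Wittig reaction with (triphenylphosphoranylidene)acetaldehyde (toluene, 80 °C) gives the (E)-enal F6. Acetalisation (HC(OEt)3, EtOH, PPTS) rejoins the route at 8.

Further compounds
F1 | step 9 | iminium trifluoroacetate formed from 18 and (2R,5R)-5-benzyl-2-tert-butyl-3-methylimidazolidin-4-one | CN1C(=O)[C@@H](Cc2ccccc2)[N+](=C/C=C/C(C)(C)[C@H](OC(=O)CC(C)C)CC/C(C)=C(\COc3ccc4ccc(=O)oc4c3)C(=C)C[Si](C)(C)C)[C@H]1C(C)(C)C.[O-]C(=O)C(F)(F)F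
F2 | step 9 | iminium trifluoroacetate of cycloadduct 19 with the same imidazolidinone | C[Si](C)(C)CC=1C[C@@H](C=[N+]3[C@@H](C(C)(C)C)N(C)C(=O)[C@H]3Cc4ccccc4)[C@@H]2C(C)(C)[C@H](OC(=O)CC(C)C)CC[C@@]2(C)C=1COc1ccc2ccc(=O)oc2c1.[O-]C(=O)C(F)(F)F
F3 | step 11 | (3R,5S,9S,10R)-8-oxo-11-[(2-oxo-2H-chromen-7-yl)oxy]-12-nordriman-3-yl 3-methylbutanoate | O=C1CC[C@@H]2C(C)(C)[C@H](OC(=O)CC(C)C)CC[C@@]2(C)[C@H]1COc1ccc2ccc(=O)oc2c1
F4 | step 11 | (3R,5S,9R,10R)-8-oxo-11-[(2-oxo-2H-chromen-7-yl)oxy]-12-nordriman-3-yl 3-methylbutanoate | O=C1CC[C@@H]2C(C)(C)[C@H](OC(=O)CC(C)C)CC[C@@]2(C)[C@@H]1COc1ccc2ccc(=O)oc2c1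
F5 | step 4 | (3R)-1-bromo-4,4-dimethyl-5-oxopentan-3-yl 3-methylbutanoate | O=CC(C)(C)[C@H](OC(=O)CC(C)C)CCBr
F6 | step 4 | (3R,5E)-1-bromo-4,4-dimethyl-7-oxohept-5-en-3-yl 3-methylbutanoate | O=C/C=C/C(C)(C)[C@H](OC(=O)CC(C)C)CCBr
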